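**Strategy**

The spiro quaternary carbon (C5 of the spiro[4.5]decene, flanked by the aryl-ether CH, the ring CH=C(iPr) and the CHMe centre) is made by strain release and not by cycloaddition. A palladium(II)-triggered 1,2-shift expands a cyclobutanol carried on C1 of a (3S,6R)-cyclohexene made from (+)-dihydrocarvone and cyclobutanone. One operation closes the cyclopentanone, fixes the spiro centre with the migrating CH2 trans to the ring methyl and, through syn β-hydride loss of H-3, places the C6=C7 alkene while erasing the auxiliary isopropyl stereocentre. The chroman is then annulated onto the ketone through a chromone (acylation/SNAr), reductive methylation and a convex-face ionic reduction at the benzylic carbon; formylation is last.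

Key step: step 4

Remark: commercial (+)-dihydrocarvone is mainly the (2R,5R) isomer and contains some C2 epimer; step 1 equilibrates this centre, and residual cis material can only lead to methyl-epimeric diastereomers (not enantiomers) of the cyclobutanol and the spiro ketone, which are removed by chromatography.

**Route**

Step 1
Reactants: 1 (2R,5R)-2-methyl-5-(prop-1-en-2-yl)cyclohexan-1-one [(+)-dihydrocarvone]
Product: 2 (2R,5R)-2-methyl-5-(propan-2-yl)cyclohexan-1-one (trans-carvomenthone)
Conditions: H2 (1 atm), 5% Pd/C, EtOAc, rt; then NaOMe (cat.), MeOH, rt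
Reagents that add atoms: none
Why: Catalytic hydrogenation over Pd/C should saturate only the 1,1-disubstituted isopropenyl alkene (the ketone is inert), and the base treatment equilibrates the enolisable C2 centre to the diequatorial trans ketone under control of the fixed C5 centre.

Step 2
Reactants: 2 (2R,5R)-2-methyl-5-(propan-2-yl)cyclohexan-1-one; 3 2,4,6-tri(propan-2-yl)benzenesulfonohydrazide
Product: 4 (E)-N′-[(2R,5R)-2-methyl-5-(propan-2-yl)cyclohexylidene]-2,4,6-tri(propan-2-yl)benzenesulfonohydrazide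
Conditions: HCl (cat.), MeCN, rt
Reagents that add atoms: none
Why: Acid-catalysed condensation of the ketone with the sulfonyl hydrazide (hydrazone formation) should give the E-hydrazone with the sulfonamide nitrogen syn to the α-CH2, which is the geometry the next step needs.

Step 3
Reactants: 4 (E)-N′-[(2R,5R)-2-methyl-5-(propan-2-yl)cyclohexylidene]-2,4,6-tri(propan-2-yl)benzenesulfonohydrazide; 5 cyclobutanone
Product: 7 1-[(3S,6R)-6-methyl-3-(propan-2-yl)cyclohex-1-en-1-yl]cyclobutan-1-ol, via cyclohexenyllithium 6 (not isolated)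
Conditions: n-BuLi (2.2 equiv), THF–TMEDA, −78 → 0 °C; then 5, −78 °C; H2O
Reagents that add atoms: none
Why: Shapiro reaction: the hydrazone dianion, deprotonated at the less substituted α-CH2, loses sulfinate and dinitrogen to give vinyllithium 6, which adds 1,2 to the strained carbonyl of 5; neither ring stereocentre is touched.

Step 4
Reactants: 7 1-[(3S,6R)-6-methyl-3-(propan-2-yl)cyclohex-1-en-1-yl]cyclobutan-1-ol
Product: 9 (5R,10R)-10-methyl-7-(propan-2-yl)spiro[4.5]dec-6-en-1-one, via C6-palladated spiro ketone 8 (not isolated)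
Conditions: PdCl2(MeCN)2 (10 mol%), p-benzoquinone (1.5 equiv), THF, 25 → 50 °C
Reagents that add atoms: none
Why: Pd(II) binds the ring alkene of 7, a cyclobutane C–C bond anti to palladium shifts from the carbinol carbon to C1 while the hydroxyl becomes the ketone (Wacker-type semipinacol shift driven by release of four-ring strain), giving σ-alkylpalladium 8, which loses H-3 by syn β-hydride elimination, and benzoquinone returns Pd(0) to Pd(II). The closest known reaction type is the palladium(II)-mediated oxidative ring expansion of 1-alkenylcyclobutanols to α-substituted cyclopentanones. The cyclopentanone is closed not by an end-to-end cyclisation but by a suprafacial 1,2-alkyl shift that enlarges the four-membered ring by the alkene carbon C1, which thereby becomes the spiro atom. The one new stereocentre, the spiro carbon, is controlled by the anti relationship between palladium and the migrating CH2: palladium has to sit cis to H-3, that is trans to the isopropyl group and, in this 3,6-trans substrate, cis to the C6 methyl group, so the CH2 enters trans to the methyl and the carbonyl carbon ends cis to it, which is the configuration the target requires. The step needs facial selectivity, and the substrate should secure it twice: the pseudoaxial isopropyl group shields the other face of C2, and only the σ-alkylpalladium with palladium cis to H-3 has a syn β-hydrogen (the spiro carbon has none), so a wrong-face adduct cannot turn over to 9. The isopropyl-bearing stereocentre that steers the step is destroyed in the same operation and becomes the alkene carbon C7 (numbering of 7: cyclohexene C1–C6).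

Step 5
Reactants: 9 (5R,10R)-10-methyl-7-(propan-2-yl)spiro[4.5]dec-6-en-1-one; 10 2,4,6-trifluorobenzoyl chloride
Product: 12 (1R,6R)-6′,8′-difluoro-6-methyl-3-(propan-2-yl)-1′,2′-dihydro-9′H-spiro[cyclohex-2-ene-1,3′-cyclopenta[b]chromen]-9′-one, via β-diketone 11 (not isolated)
Conditions: LiHMDS (1.05 equiv), toluene, 0 °C; 10; LiHMDS (1.1 equiv); then DMF, 80 °C
Reagents that add atoms: none
Why: Claisen-type C-acylation at C2, the only enolisable position of 9, gives diketonate 11, whose ring-ketone enolate oxygen then displaces one of the two equivalent ortho-fluorines activated by the aroyl carbonyl (intramolecular SNAr) to close the γ-pyrone ring.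

Step 6
Reactants: 12 (1R,6R)-6′,8′-difluoro-6-methyl-3-(propan-2-yl)-1′,2′-dihydro-9′H-spiro[cyclohex-2-ene-1,3′-cyclopenta[b]chromen]-9′-one
Product: 14 (1R,3a′S,6R,9a′R)-6′,8′-difluoro-6,9a′-dimethyl-3-(propan-2-yl)-1′,2′,3a′,9a′-tetrahydro-9′H-spiro[cyclohex-2-ene-1,3′-cyclopenta[b]chromen]-9′-one, via lithium enolate 13 (not isolated)
Conditions: L-Selectride (1.2 equiv), THF, −78 → −40 °C; then MeI (5 equiv), DMPU, −40 → 0 °C
Reagents that add atoms: iodomethane, CI
Why: Reductive alkylation of an enone (conjugate hydride addition, then enolate C-alkylation): hydride should enter C3a′ from the face of the sp2 CH (cyclohexene C2) of the spiro ring, opposite to cyclohexene C6 whose methyl group leans over this carbon, and iodomethane then has to add cis to that new hydrogen because only the cis-fused 6–5 ring junction is accessible, which sets both new centres.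

Step 7
Reactants: 14 (1R,3a′S,6R,9a′R)-6′,8′-difluoro-6,9a′-dimethyl-3-(propan-2-yl)-1′,2′,3a′,9a′-tetrahydro-9′H-spiro[cyclohex-2-ene-1,3′-cyclopenta[b]chromen]-9′-one
Product: 15 (1R,3a′S,6R,9a′R)-6′,8′-bis(benzyloxy)-6,9a′-dimethyl-3-(propan-2-yl)-1′,2′,3a′,9a′-tetrahydro-9′H-spiro[cyclohex-2-ene-1,3′-cyclopenta[b]chromen]-9′-one
Conditions: BnOH (3 equiv), NaH (3 equiv), DMF, 0 → 60 °C
Reagents that add atoms: benzyl alcohol, OCc1ccccc1
Why: Double nucleophilic aromatic substitution: both fluorines are activated (ortho and para) by the C9′ carbonyl and are replaced by benzyloxide, while the quaternary C9a′ rules out enolisation and retro-oxa-Michael opening.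

Step 8
Reactants: 15 (1R,3a′S,6R,9a′R)-6′,8′-bis(benzyloxy)-6,9a′-dimethyl-3-(propan-2-yl)-1′,2′,3a′,9a′-tetrahydro-9′H-spiro[cyclohex-2-ene-1,3′-cyclopenta[b]chromen]-9′-one; 16 isobutyllithium
Product: 17 (1R,3a′S,6R,9a′R)-6′,8′-bis(benzyloxy)-6,9a′-dimethyl-9′-(2-methylpropyl)-3-(propan-2-yl)-1′,2′,3a′,9a′-tetrahydro-9′H-spiro[cyclohex-2-ene-1,3′-cyclopenta[b]chromen]-9′-ol (C9′ configuration not controlled)
Conditions: 16 (3 equiv), anhydrous CeCl3 (3 equiv), THF, −78 °C; H2O
Reagents that add atoms: none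
Why: 1,2-Addition of the organocerium reagent made from 16 to the hindered, non-enolisable aryl ketone, cerium suppressing β-hydride reduction; the configuration of the new carbinol centre is irrelevant because it is ionised in step 9.

Step 9
Reactants: 17 (1R,3a′S,6R,9a′R)-6′,8′-bis(benzyloxy)-6,9a′-dimethyl-9′-(2-methylpropyl)-3-(propan-2-yl)-1′,2′,3a′,9a′-tetrahydro-9′H-spiro[cyclohex-2-ene-1,3′-cyclopenta[b]chromen]-9′-ol
Product: 19 (1R,3a′R,6R,9′R,9a′S)-6′,8′-bis(benzyloxy)-6,9a′-dimethyl-9′-(2-methylpropyl)-3-(propan-2-yl)-1′,2′,3a′,9a′-tetrahydro-9′H-spiro[cyclohex-2-ene-1,3′-cyclopenta[b]chromene], via benzylic cation 18 (not isolated)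
Conditions: Et3SiH (5 equiv), TFA (3 equiv), CH2Cl2, −40 → −20 °C
Reagents that add atoms: none
Why: Ionic hydrogenation: the tertiary benzylic alcohol ionises to the trialkoxy-stabilised cation 18, which should take hydride from Et3SiH on the convex face of the cis-fused pyran–cyclopentane unit, anti to the pseudoaxial cyclopentane CH2 and syn to the angular methyl, so that H-9′ ends cis to the 9a′-methyl, while the isolated trisubstituted alkene is not protonated by dilute TFA at low temperature.

Step 10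
Reactants: 19 (1R,3a′R,6R,9′R,9a′S)-6′,8′-bis(benzyloxy)-6,9a′-dimethyl-9′-(2-methylpropyl)-3-(propan-2-yl)-1′,2′,3a′,9a′-tetrahydro-9′H-spiro[cyclohex-2-ene-1,3′-cyclopenta[b]chromene]
Product: 20 (1R,3a′R,6R,9′R,9a′S)-6,9a′-dimethyl-9′-(2-methylpropyl)-3-(propan-2-yl)-1′,2′,3a′,9a′-tetrahydro-9′H-spiro[cyclohex-2-ene-1,3′-cyclopenta[b]chromene]-6′,8′-diol
Conditions: BCl3 (4 equiv), pentamethylbenzene (6 equiv), CH2Cl2, −78 °C; MeOH, then H2O
Reagents that add atoms: none
Why: Lewis-acid cleavage of aryl benzyl ethers with pentamethylbenzene as a non-basic benzyl-cation scavenger, at a temperature where the secondary alkyl aryl ether of the pyran and the alkene are expected to survive.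

Step 11
Reactants: 20 (1R,3a′R,6R,9′R,9a′S)-6,9a′-dimethyl-9′-(2-methylpropyl)-3-(propan-2-yl)-1′,2′,3a′,9a′-tetrahydro-9′H-spiro[cyclohex-2-ene-1,3′-cyclopenta[b]chromene]-6′,8′-diol
Product: 21 (1R,3a′R,6R,9′R,9a′S)-6′,8′-dihydroxy-6,9a′-dimethyl-9′-(2-methylpropyl)-3-(propan-2-yl)-1′,2′,3a′,9a′-tetrahydro-9′H-spiro[cyclohex-2-ene-1,3′-cyclopenta[b]chromene]-5′,7′-dicarbaldehyde (CNP0121396.1)
Conditions: POCl3 (6 equiv), DMF, 0 → 50 °C; then aq. NaOAc, 60 °C
Reagents that add atoms: N,N-dimethylformamide, CN(C)C=O; water, O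
Why: Double Vilsmeier–Haack formylation: C5′ and C7′ are the only free ring positions and each is ortho or para to three oxygen donors, the chloroiminium electrophile does not attack the unactivated alkene, and hydrolysis of the bis-iminium salt gives the dialdehyde.

**Compound list**

1 | (2R,5R)-2-methyl-5-(prop-1-en-2-yl)cyclohexan-1-one [(+)-dihydrocarvone] | O=C1C[C@H](C(C)=C)CC[C@H]1C | starting material
2 | (2R,5R)-2-methyl-5-(propan-2-yl)cyclohexan-1-one (trans-carvomenthone) | O=C1C[C@H](C(C)C)CC[C@H]1C | intermediate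
3 | 2,4,6-tri(propan-2-yl)benzenesulfonohydrazide | CC(C)c1cc(C(C)C)c(S(=O)(=O)NN)c(C(C)C)c1 | starting material
4 | (E)-N′-[(2R,5R)-2-methyl-5-(propan-2-yl)cyclohexylidene]-2,4,6-tri(propan-2-yl)benzenesulfonohydrazide | CC(C)c1cc(C(C)C)c(S(=O)(=O)N/N=C2\C[C@H](C(C)C)CC[C@H]2C)c(C(C)C)c1 | intermediate
5 | cyclobutanone | O=C1CCC1 | starting material
6 | [(3S,6R)-6-methyl-3-(propan-2-yl)cyclohex-1-en-1-yl]lithium | [Li]C1=C[C@H](C(C)C)CC[C@H]1C | intermediate
7 | 1-[(3S,6R)-6-methyl-3-(propan-2-yl)cyclohex-1-en-1-yl]cyclobutan-1-ol | OC1(CCC1)C2=C[C@H](C(C)C)CC[C@H]2C | intermediate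
8 | chlorido[(5S,10R)-10-methyl-1-oxo-7-(propan-2-yl)spiro[4.5]decan-6-yl]palladium(II), Pd cis to H-7 and to the C10 methyl group (further ligands omitted) | O=C2CCC[C@@]21[C@@H]([Pd]Cl)[C@H](C(C)C)CC[C@H]1C | intermediate
9 | (5R,10R)-10-methyl-7-(propan-2-yl)spiro[4.5]dec-6-en-1-one | O=C2CCC[C@@]21C=C(C(C)C)CC[C@H]1C | intermediate
10 | 2,4,6-trifluorobenzoyl chloride | O=C(Cl)c1c(F)cc(F)cc1F | starting material
11 | (5R,10R)-10-methyl-7-(propan-2-yl)-2-(2,4,6-trifluorobenzoyl)spiro[4.5]dec-6-en-1-one (C2 epimers/enol, as lithium diketonate in the flask) | O=C2C(C(=O)c3c(F)cc(F)cc3F)CC[C@@]21C=C(C(C)C)CC[C@H]1C | intermediate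
12 | (1R,6R)-6′,8′-difluoro-6-methyl-3-(propan-2-yl)-1′,2′-dihydro-9′H-spiro[cyclohex-2-ene-1,3′-cyclopenta[b]chromen]-9′-one | O=C3c4c(F)cc(F)cc4OC2=C3CC[C@@]21C=C(C(C)C)CC[C@H]1C | intermediate
13 | lithium (1R,3a′S,6R)-6′,8′-difluoro-6-methyl-3-(propan-2-yl)-1′,2′-dihydro-3a′H-spiro[cyclohex-2-ene-1,3′-cyclopenta[b]chromen]-9′-olate (enolate, H-3a′ cis to cyclohexene C2) | [Li]OC3=C4CC[C@@]1(C=C(C(C)C)CC[C@H]1C)[C@@H]4Oc5cc(F)cc(F)c35 | intermediate
14 | (1R,3a′S,6R,9a′R)-6′,8′-difluoro-6,9a′-dimethyl-3-(propan-2-yl)-1′,2′,3a′,9a′-tetrahydro-9′H-spiro[cyclohex-2-ene-1,3′-cyclopenta[b]chromen]-9′-one | O=C1c2c(F)cc(F)cc2O[C@@H]2[C@@]1(C)CC[C@@]21C=C(C(C)C)CC[C@H]1C | intermediate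
15 | (1R,3a′S,6R,9a′R)-6′,8′-bis(benzyloxy)-6,9a′-dimethyl-3-(propan-2-yl)-1′,2′,3a′,9a′-tetrahydro-9′H-spiro[cyclohex-2-ene-1,3′-cyclopenta[b]chromen]-9′-one | O=C1c2c(OCc3ccccc3)cc(OCc3ccccc3)cc2O[C@@H]2[C@@]1(C)CC[C@@]21C=C(C(C)C)CC[C@H]1C | intermediate
16 | isobutyllithium (2-methylpropyllithium) | [Li]CC(C)C | starting material
17 | (1R,3a′S,6R,9a′R)-6′,8′-bis(benzyloxy)-6,9a′-dimethyl-9′-(2-methylpropyl)-3-(propan-2-yl)-1′,2′,3a′,9a′-tetrahydro-9′H-spiro[cyclohex-2-ene-1,3′-cyclopenta[b]chromen]-9′-ol (C9′ not assigned) | CC(C)CC1(O)c2c(OCc3ccccc3)cc(OCc3ccccc3)cc2O[C@@H]2[C@@]1(C)CC[C@@]21C=C(C(C)C)CC[C@H]1C | intermediate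
18 | C9′ benzylic carbocation derived from 17 by loss of hydroxide (other centres as in 17) | CC(C)C[C+]1c2c(OCc3ccccc3)cc(OCc3ccccc3)cc2O[C@@H]2[C@@]1(C)CC[C@@]21C=C(C(C)C)CC[C@H]1C | intermediate
19 | (1R,3a′R,6R,9′R,9a′S)-6′,8′-bis(benzyloxy)-6,9a′-dimethyl-9′-(2-methylpropyl)-3-(propan-2-yl)-1′,2′,3a′,9a′-tetrahydro-9′H-spiro[cyclohex-2-ene-1,3′-cyclopenta[b]chromene] | CC(C)C[C@H]1c2c(OCc3ccccc3)cc(OCc3ccccc3)cc2O[C@@H]2[C@@]1(C)CC[C@@]21C=C(C(C)C)CC[C@H]1C | intermediate
20 | (1R,3a′R,6R,9′R,9a′S)-6,9a′-dimethyl-9′-(2-methylpropyl)-3-(propan-2-yl)-1′,2′,3a′,9a′-tetrahydro-9′H-spiro[cyclohex-2-ene-1,3′-cyclopenta[b]chromene]-6′,8′-diol | CC(C)C[C@H]1c2c(O)cc(O)cc2O[C@@H]2[C@@]1(C)CC[C@@]21C=C(C(C)C)CC[C@H]1C | intermediate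
21 | (1R,3a′R,6R,9′R,9a′S)-6′,8′-dihydroxy-6,9a′-dimethyl-9′-(2-methylpropyl)-3-(propan-2-yl)-1′,2′,3a′,9a′-tetrahydro-9′H-spiro[cyclohex-2-ene-1,3′-cyclopenta[b]chromene]-5′,7′-dicarbaldehyde | CC(C)C[C@H]1c2c(O)c(C=O)c(O)c(C=O)c2O[C@@H]2[C@@]1(C)CC[C@@]21C=C(C(C)C)CC[C@H]1C | target

**Totals and risks**

Total step count: 11. Longest linear sequence: 11 steps (1 → 21).

Steps most likely to fail:

Step 4. Palladium may bind the wrong alkene face, or the palladium alkoxide may open the cyclobutanol by β-carbon elimination, so that no σ-alkylpalladium with a syn β-hydrogen forms and the catalyst does not turn over. The fallback sets out from 7 and replaces the metal-triggered shift by an epoxide-triggered one. Hydroxyl-directed epoxidation (VO(acac)2, t-BuOOH, CH2Cl2), expected on the face away from the isopropyl group, should give 1-[(2R,5S)-2-methyl-5-(propan-2-yl)-7-oxabicyclo[4.1.0]heptan-1-yl]cyclobutan-1-ol (epoxide oxygen cis to the methyl group) F1. BF3·OEt2 at −78 °C should then open the epoxide at the tertiary carbon with anti migration of the cyclobutane CH2 to give (5R,6S,7S,10R)-6-hydroxy-10-methyl-7-(propan-2-yl)spiro[4.5]decan-1-one F2. Burgess reagent removes the hydroxyl together with the cis-disposed H-7 by syn elimination, and the sequence comes back to the route at 9.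

Step 6. Hydride transfer to the fully substituted β-carbon next to the spiro centre may be slower than 1,2-reduction of the carbonyl, or may not occur at all. The fallback sets out from 11 (step 5 stopped before the DMF heating and the diketone isolated) and makes the ring junction before the pyran is closed. C-methylation (MeI, K2CO3, acetone, rt), expected from the face of the ring CH=, should give (2R,5R,10R)-2,10-dimethyl-7-(propan-2-yl)-2-(2,4,6-trifluorobenzoyl)spiro[4.5]dec-6-en-1-one F3. LiBH4 then reduces both ketones, with hydride entering the ring carbonyl anti to the aroyl-derived substituent, to give (5R,10R)-2-[hydroxy(2,4,6-trifluorophenyl)methyl]-2,10-dimethyl-7-(propan-2-yl)spiro[4.5]dec-6-en-1-ol (ring hydroxyl cis to the carbinol side chain) F4. NaH in THF closes the pyran by SNAr of the ring alkoxide on an ortho-fluorine to give the 9′-alcohol corresponding to 14 (C9′ epimers) F5. Dess–Martin oxidation of this benzylic alcohol comes back to the route at 14.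

Step 8. The branched organometallic may reduce the hindered, electron-rich ketone by β-hydride transfer or fail to add. The fallback sets out from 15 and uses an allyl transfer through a six-membered transition state. 2-Methylallylmagnesium chloride (THF, 0 °C) should give the 9′-(2-methylprop-2-en-1-yl) carbinol corresponding to 17 F6. Diimide (TsNHNH2, NaOAc, DME–H2O, reflux) should saturate only the 1,1-disubstituted alkene, and the sequence comes back to the route at 17.

**Further compounds**

F1 | step 4 | 1-[(2R,5S)-2-methyl-5-(propan-2-yl)-7-oxabicyclo[4.1.0]heptan-1-yl]cyclobutan-1-ol (epoxide oxygen cis to methyl, trans to isopropyl) | OC1(CCC1)[C@]23O[C@H]2[C@H](C(C)C)CC[C@H]3C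
F2 | step 4 | (5R,6S,7S,10R)-6-hydroxy-10-methyl-7-(propan-2-yl)spiro[4.5]decan-1-one | O=C2CCC[C@@]21[C@@H](O)[C@H](C(C)C)CC[C@H]1C
F3 | step 6 | (2R,5R,10R)-2,10-dimethyl-7-(propan-2-yl)-2-(2,4,6-trifluorobenzoyl)spiro[4.5]dec-6-en-1-one | O=C2[C@](C)(C(=O)c3c(F)cc(F)cc3F)CC[C@@]21C=C(C(C)C)CC[C@H]1C
F4 | step 6 | (5R,10R)-2-[hydroxy(2,4,6-trifluorophenyl)methyl]-2,10-dimethyl-7-(propan-2-yl)spiro[4.5]dec-6-en-1-ol (ring hydroxyl cis to the carbinol side chain; carbinol carbon not assigned) | O[C@@H]2[C@](C)(C(O)c3c(F)cc(F)cc3F)CC[C@@]21C=C(C(C)C)CC[C@H]1C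
F5 | step 6 | 6′,8′-difluoro-6,9a′-dimethyl-3-(propan-2-yl)-1′,2′,3a′,9a′-tetrahydro-9′H-spiro[cyclohex-2-ene-1,3′-cyclopenta[b]chromen]-9′-ol (ring centres as in 14; C9′ epimers) | OC1c2c(F)cc(F)cc2O[C@@H]2[C@@]1(C)CC[C@@]21C=C(C(C)C)CC[C@H]1C
F6 | step 8 | 6′,8′-bis(benzyloxy)-6,9a′-dimethyl-9′-(2-methylprop-2-en-1-yl)-3-(propan-2-yl)-1′,2′,3a′,9a′-tetrahydro-9′H-spiro[cyclohex-2-ene-1,3′-cyclopenta[b]chromen]-9′-ol (ring centres as in 15; C9′ not assigned) | CC(=C)CC1(O)c2c(OCc3ccccc3)cc(OCc3ccccc3)cc2O[C@@H]2[C@@]1(C)CC[C@@]21C=C(C(C)C)CC[C@H]1C
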